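**Retrosynthetic overview**
- Target 12 is the hexabenzyl ether 11 after one global hydrogenolysis; no stereocenter is present.
- The strategy rests on this feature: in ring B the carbon bearing the ring A oxygen, and in ring C the carbon bearing the ring B oxygen, each have an oxygenated neighbour carbon. Each such pair is therefore the diazo carbon and the carbonyl carbon of one 3,5-dioxygenated o-quinone diazide (9).
- Both aryl C–O bonds are cut there: carbene O–H insertion of 9 into the ring A phenol 4 gives A–O–B (10). The carbonyl oxygen freed on ring B is the hydroxyl that then takes a second unit of 9 to give A–O–B–O–C (11).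
- No ring is constructed; all three rings come from phloroglucinol cores (4 from phloroglucinol, 9 from 2-nitrophloroglucinol).

Key step: step 8

Assumption: 2-nitrophloroglucinol is taken as purchasable, and quinone diazide 9 is drawn as the diazo ketone, which is the same species as the 2-diazoniophenolate.

**Route**

Step 1
Reactants: 1 phloroglucinol
Product: 2 phloroglucinol triacetate (benzene-1,3,5-triyl triacetate)
Conditions: Ac2O, pyridine, cat. DMAP, 0 °C to rt
Reagents that add atoms: acetic anhydride CC(=O)OC(C)=O
Why: Exhaustive O-acetylation of a phenol is routine and masks the C-nucleophilic phloroglucinol for a clean O-benzylation in the next step.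

Step 2
Reactants: 2 phloroglucinol triacetate
Product: 3 1,3,5-tris(benzyloxy)benzene
Conditions: BnCl, NaH, DMF, H2O (3 equiv, slow addition), 0 °C to rt
Reagents that add atoms: benzyl chloride ClCc1ccccc1
Why: Benzylative deacetylation, in which hydroxide formed in situ releases each phenoxide slowly in the presence of benzyl chloride, so Williamson O-alkylation should outrun C-benzylation of the phloroglucinol nucleus.

Step 3
Reactants: 3 1,3,5-tris(benzyloxy)benzene
Product: 4 3,5-bis(benzyloxy)phenol
Conditions: EtSNa (1.3 equiv), DMF, 130 °C; aq. HCl work-up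
Reagents that add atoms: none
Why: Thiolate SN2 dealkylation at one benzylic carbon should stop after a single cleavage, because the resulting electron-rich phenoxide is a far poorer leaving group for a second displacement.

Step 4
Reactants: 5 2-nitrophloroglucinol
Product: 6 3,5-bis(benzyloxy)-2-nitrophenol
Conditions: BnBr (2.05 equiv), K2CO3, DMF, 0 °C to rt
Reagents that add atoms: benzyl bromide BrCc1ccccc1
Why: Williamson etherification should take the para hydroxyl and one of the two equivalent ortho hydroxyls and leave the last one, which is chelated to the nitro group and least nucleophilic, as in the selective dialkylation of 2-acylphloroglucinols.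

Step 5
Reactants: 6 3,5-bis(benzyloxy)-2-nitrophenol
Product: 7 2-amino-3,5-bis(benzyloxy)phenol
Conditions: Na2S2O4, THF–H2O, 50 °C, argon; used at once
Reagents that add atoms: none
Why: Dithionite reduction of a nitroarene to the aniline leaves benzyl ethers untouched, which catalytic hydrogenation would not.

Step 6
Reactants: 7 2-amino-3,5-bis(benzyloxy)phenol
Product: 9 3,5-bis(benzyloxy)-2-diazocyclohexa-3,5-dien-1-one (o-quinone diazide), via 2,4-bis(benzyloxy)-6-hydroxybenzenediazonium chloride 8 (not isolated)
Conditions: isoamyl nitrite, HCl, EtOH–THF, −5 to 0 °C, dark; then aq. NaHCO3, CH2Cl2 extraction, kept cold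
Reagents that add atoms: 3-methylbutyl nitrite (isoamyl nitrite) CC(C)CCON=O
Why: Diazotization of an o-aminophenol followed by deprotonation of the o-hydroxydiazonium salt is the classical entry to o-quinone diazides, and here the zwitterion is stabilized by two donor benzyloxy groups.

Step 7
Reactants: 4 3,5-bis(benzyloxy)phenol (3 equiv, excess recovered); 9 3,5-bis(benzyloxy)-2-diazocyclohexa-3,5-dien-1-one
Product: 10 3,5-bis(benzyloxy)-2-[3,5-bis(benzyloxy)phenoxy]phenol (A–O–B, free ring B hydroxyl)
Conditions: Rh2(OAc)4 (2 mol%), 4 Å MS, dry DCE, 55 °C, dark, syringe-pump addition of 9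
Reagents that add atoms: none
Why: Proposed new method: Rh2(OAc)4 should extrude N2 from 9 to a quinoid carbenoid of divalent rhodium, the hydroxyl of 4 should add to the carbene carbon as an oxonium ylide, and a proton shift to the adjacent carbonyl oxygen should rearomatize the ring to the o-aryloxyphenol; the closest known reaction types are Rh2(OAc)4-catalysed O–H insertion of phenols into carbenoids from alpha-diazo carbonyl compounds and 2-diazo-1,3-diones and carbene transfer from diazonaphthoquinones.

Step 8
Reactants: 10 3,5-bis(benzyloxy)-2-[3,5-bis(benzyloxy)phenoxy]phenol; 9 3,5-bis(benzyloxy)-2-diazocyclohexa-3,5-dien-1-one (1.3 equiv)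
Product: 11 hexa-O-benzyl triphloroethol A, 3,5-bis(benzyloxy)-2-{3,5-bis(benzyloxy)-2-[3,5-bis(benzyloxy)phenoxy]phenoxy}phenol
Conditions: Rh2(OAc)4 (3 mol%), 4 Å MS, dry DCE, 55–60 °C, dark, syringe-pump addition of 9, stopped at high conversion of 10
Reagents that add atoms: none
Why: Proposed new method: Rh2(OAc)4 should expel N2 from 9 to give an electrophilic quinoid carbenoid, to which the ring B hydroxyl of 10 adds as an oxonium ylide; proton transfer to the neighbouring carbonyl oxygen through a five-membered transition state then rearomatizes the ring, so the former diazo carbon becomes the ring C carbon bound to the ring B oxygen and the former carbonyl becomes the flanking ring C hydroxyl. The closest known reaction types are O–H insertion of phenols and alcohols into carbenoids from alpha-diazo carbonyl compounds and 2-diazo-1,3-diones under Rh2(OAc)4 or copper catalysis, and carbene transfer from diazonaphthoquinones; a benzenoid 3,5-dialkoxy quinone diazide reacting with a hindered, electron-rich phenol is the untested part. No ring is closed, only the aryl C–O bond between ring B oxygen and ring C is formed, and no stereocenter arises. The step needs O–H insertion to win over C-arylation of the electron-rich rings, Wolff ring contraction and a further insertion into the new hydroxyl of 11. The oxophilic carbenoid with its built-in proton acceptor, exclusion of light and water, slow addition of a small excess of 9 and the shielding of the new hydroxyl by the adjacent crowded ether should secure this. The position of the new bond is fixed by the diazo carbon, so no choice among the three oxygens of ring C has to be made.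

Step 9
Reactants: 11 hexa-O-benzyl triphloroethol A
Product: 12 triphloroethol A
Conditions: H2 (1 atm), 10% Pd/C, degassed THF–MeOH, rt; filtration and concentration under argon
Reagents that add atoms: none
Why: Hydrogenolysis of benzyl aryl ethers over palladium on carbon should release all six phenols while the diaryl ether bonds stay intact; the air-sensitive polyphenol can be purified as its peracetate if needed.

**Compound list**
1 | phloroglucinol | Oc1cc(O)cc(O)c1 | starting material
2 | phloroglucinol triacetate | CC(=O)Oc1cc(OC(C)=O)cc(OC(C)=O)c1 | intermediate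
3 | 1,3,5-tris(benzyloxy)benzene | c1ccc(COc2cc(OCc3ccccc3)cc(OCc3ccccc3)c2)cc1 | intermediate
4 | 3,5-bis(benzyloxy)phenol | Oc1cc(OCc2ccccc2)cc(OCc2ccccc2)c1 | intermediate
5 | 2-nitrophloroglucinol | O=[N+]([O-])c1c(O)cc(O)cc1O | starting material
6 | 3,5-bis(benzyloxy)-2-nitrophenol | O=[N+]([O-])c1c(O)cc(OCc2ccccc2)cc1OCc1ccccc1 | intermediate
7 | 2-amino-3,5-bis(benzyloxy)phenol | Nc1c(O)cc(OCc2ccccc2)cc1OCc1ccccc1 | intermediate
8 | 2,4-bis(benzyloxy)-6-hydroxybenzenediazonium chloride | N#[N+]c1c(O)cc(OCc2ccccc2)cc1OCc1ccccc1.[Cl-] | intermediate (not isolated)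
9 | 3,5-bis(benzyloxy)-2-diazocyclohexa-3,5-dien-1-one | [N-]=[N+]=C1C(=O)C=C(OCc2ccccc2)C=C1OCc1ccccc1 | intermediate
10 | 3,5-bis(benzyloxy)-2-[3,5-bis(benzyloxy)phenoxy]phenol | Oc1cc(OCc2ccccc2)cc(OCc2ccccc2)c1Oc1cc(OCc2ccccc2)cc(OCc2ccccc2)c1 | intermediate
11 | hexa-O-benzyl triphloroethol A | Oc1cc(OCc2ccccc2)cc(OCc2ccccc2)c1Oc1cc(OCc2ccccc2)cc(OCc2ccccc2)c1Oc1cc(OCc2ccccc2)cc(OCc2ccccc2)c1 | intermediate
12 | triphloroethol A | Oc1cc(O)cc(Oc2c(O)cc(O)cc2Oc2c(O)cc(O)cc2O)c1 | target

**Step count**
Total: 9 steps. Longest linear sequence: 6 steps (steps 4, 5, 6, 7, 8, 9 from 2-nitrophloroglucinol; the arm from phloroglucinol through steps 1, 2, 3, 7, 8, 9 is equally long).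

**Steps most likely to fail**

1. Step 8 (proposed new method). The carbenoid may attack a ring carbon of the electron-rich partner instead of the hindered hydroxyl, may undergo Wolff ring contraction, or may insert again into the newly formed phenol. The fallback sets out from 10 and from 3 and comes back at 12. Bromination of 3 with NBS in MeCN at 0 °C should give 2-bromo-1,3,5-tris(benzyloxy)benzene F1, since its three free ring positions are equivalent. An Ullmann diaryl ether coupling of 10 with F1 (CuI, picolinic acid, K3PO4, DMSO, 110 °C, or stoichiometric copper in pyridine if needed) should give hepta-O-benzyl triphloroethol A F2. Hydrogenolysis of F2 under the conditions of step 9 then gives 12 directly.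

2. Step 7 (proposed new method). The same competition between O–H insertion, C-arylation of 4 and Wolff rearrangement applies, together with consumption of the product by a second carbenoid. The fallback sets out from 7 and 4 and comes back at 10. Amine 7 is diazotized as in step 6 and the diazonium salt 8 is treated with KI to give 3,5-bis(benzyloxy)-2-iodophenol F3. The hydroxyl is protected with MOMCl and iPr2NEt to give 1,5-bis(benzyloxy)-2-iodo-3-(methoxymethoxy)benzene F4. Ullmann coupling of F4 with 4 (CuI, picolinic acid, K3PO4, DMSO, 100 °C) should give the methoxymethyl ether of 10, F5. Dilute HCl in MeOH removes the acetal and returns 10.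

3. Step 6. The very electron-rich ring may undergo C-nitrosation, azo coupling between the diazonium ion and unreacted amine, or oxidation of the aminophenol before diazotization is complete. The fallback sets out from 4 and comes back at 9. Ortho-oxidation of 4 with IBX in DMF should give 3,5-bis(benzyloxy)cyclohexa-3,5-diene-1,2-dione F6; the two ortho positions are equivalent. Condensation with tosylhydrazide in cold EtOH is expected at the C2 carbonyl, because the C1 carbonyl is deactivated as a vinylogous ester by both benzyloxy groups; this should give the mono-tosylhydrazone F7. Treatment with Et3N or basic alumina in CH2Cl2 eliminates sulfinate (Bamford–Stevens-type diazo formation) and gives 9.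

**Further compounds**
F1 | step 8 | 2-bromo-1,3,5-tris(benzyloxy)benzene | Brc1c(OCc2ccccc2)cc(OCc2ccccc2)cc1OCc1ccccc1
F2 | step 8 | hepta-O-benzyl triphloroethol A | C(Oc1cc(OCc2ccccc2)cc(Oc2c(OCc3ccccc3)cc(OCc3ccccc3)cc2Oc2c(OCc3ccccc3)cc(OCc3ccccc3)cc2OCc2ccccc2)c1)c1ccccc1
F3 | step 7 | 3,5-bis(benzyloxy)-2-iodophenol | Oc1cc(OCc2ccccc2)cc(OCc2ccccc2)c1I
F4 | step 7 | 1,5-bis(benzyloxy)-2-iodo-3-(methoxymethoxy)benzene | COCOc1cc(OCc2ccccc2)cc(OCc2ccccc2)c1I
F5 | step 7 | 1,5-bis(benzyloxy)-2-[3,5-bis(benzyloxy)phenoxy]-3-(methoxymethoxy)benzene | COCOc1cc(OCc2ccccc2)cc(OCc2ccccc2)c1Oc1cc(OCc2ccccc2)cc(OCc2ccccc2)c1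
F6 | step 6 | 3,5-bis(benzyloxy)cyclohexa-3,5-diene-1,2-dione | O=C1C(=O)C(OCc2ccccc2)=CC(OCc2ccccc2)=C1
F7 | step 6 | 3,5-bis(benzyloxy)cyclohexa-3,5-diene-1,2-dione 2-tosylhydrazone | Cc1ccc(cc1)S(=O)(=O)NN=C1C(=O)C=C(OCc2ccccc2)C=C1OCc1ccccc1
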